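**Retrosynthetic overview**

1. The target, epioritin-(4β→6)-epioritin-4α-ol, is reached by global hydrogenolysis of its hepta-O-benzyl ether.
2. The strategy rests on the all-cis triad of lower ring C fused to phenolic ring A (lower): C2 (aryl ether to O1), C3 (OH) and C4 (OH). This triad maps onto the benzylic epoxide carbon, the epoxide oxygen and the aldehyde carbon of a cis-3-arylglycidaldehyde, so C4–C4a and O1–C2 are disconnected in one [3+3] annulation of a metal phenoxide.
3. The interflavan bond C4 (upper)–C6 (lower) comes from Friedel–Crafts arylation of an upper flavan C4 cation, para to the hydroxyl of a 2,3-bis(benzyloxy)phenol whose ortho carbon is blocked by bromine; the bromine is then removed.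
4. Upper ring C comes from an ortho-lithiated phenoxide and the same cis-epoxy aldehyde, followed by acid ring closure (known chemistry; C4 is ionised later).
5. The epoxy aldehyde comes from a Z-cinnamate by Jacobsen–Katsuki epoxidation and partial reduction. Ring order: upper ring C (step 7), then lower ring C (step 11).

Key step: step 11

Remark on the chemistry: in the usual flavan drawing the target is 2α-aryl, 3α-OH, 4β-aryl in the upper unit (2R,3R,4S) and 2α-aryl, 3α-OH, 4α-OH in the lower unit (2R,3R,4R). Compounds 11, 12 and 13 are carried as C4 epimers, because both epimers give the same cation in step 9.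

**Route**

Step 1
Reactants: 1 2,3-dihydroxybenzaldehyde
Product: 2 2,3-bis(benzyloxy)benzaldehyde
Conditions: BnBr (2.3 equiv), K2CO3, DMF, 60 °C
Reagents that add atoms: benzyl bromide, BrCc1ccccc1
Why: Williamson etherification of both phenolic hydroxyls; no stereocentre is involved.

Step 2
Reactants: 2 2,3-bis(benzyloxy)benzaldehyde
Product: 4 2,3-bis(benzyloxy)phenol, via aryl formate 3 (not isolated)
Conditions: mCPBA, CH2Cl2, rt; then K2CO3 (cat.), MeOH, rt
Reagents that add atoms: mCPBA, OOC(=O)c1cccc(Cl)c1
Why: Baeyer–Villiger oxidation of the electron-rich ortho-alkoxybenzaldehyde proceeds with aryl migration to the formate, which is cleaved by methanolysis (Dakin-type aldehyde-to-phenol conversion).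

Step 3
Reactants: 4 2,3-bis(benzyloxy)phenol
Product: 5 6-bromo-2,3-bis(benzyloxy)phenol
Conditions: NBS (1.0 equiv), i-Pr2NH (0.1 equiv), CH2Cl2, 0 °C
Reagents that add atoms: N-bromosuccinimide, O=C1CCC(=O)N1Br
Why: Amine-mediated electrophilic bromination of phenols delivers bromine ortho to the hydroxyl through a hydrogen-bonded N-bromoamine, and C6 is the only free ortho position; any para isomer is removed by chromatography.

Step 4
Reactants: 6 4-benzyloxybenzaldehyde
Product: 7 ethyl (Z)-3-[4-(benzyloxy)phenyl]prop-2-enoate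
Conditions: (CF3CH2O)2P(O)CH2CO2Et, KHMDS, 18-crown-6, THF, −78 °C
Reagents that add atoms: ethyl 2-[bis(2,2,2-trifluoroethoxy)phosphoryl]acetate, CCOC(=O)CP(=O)(OCC(F)(F)F)OCC(F)(F)F
Why: Still–Gennari variant of the Horner–Wadsworth–Emmons olefination, in which fast irreversible elimination from the kinetic adduct gives the Z-enoate with aromatic aldehydes.

Step 5
Reactants: 7 ethyl (Z)-3-[4-(benzyloxy)phenyl]prop-2-enoate
Product: 8 ethyl (2S,3S)-3-[4-(benzyloxy)phenyl]oxirane-2-carboxylate (cis)
Conditions: (S,S)-[N,N'-bis(3,5-di-tert-butylsalicylidene)cyclohexane-1,2-diaminato]MnCl (6 mol%), 4-phenylpyridine N-oxide (0.25 equiv), aq. NaOCl (pH 11), CH2Cl2, 4 °C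
Reagents that add atoms: sodium hypochlorite, [Na+].[O-]Cl
Why: Jacobsen–Katsuki epoxidation, for which cis-cinnamate esters are a privileged substrate class; the (S,S) catalyst should give the (2S,3S) cis-epoxide (mirror image of the sense known for the parent cis-cinnamate with the (R,R) catalyst), and the ester group keeps the electron-rich aryl epoxide isolable; the minor trans-epoxide is removed by chromatography.

Step 6
Reactants: 8 ethyl (2S,3S)-3-[4-(benzyloxy)phenyl]oxirane-2-carboxylate
Product: 9 (2S,3S)-3-[4-(benzyloxy)phenyl]oxirane-2-carbaldehyde (cis)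
Conditions: i-Bu2AlH (1.05 equiv), CH2Cl2, −78 °C; aq. potassium sodium tartrate; used at once
Reagents that add atoms: none
Why: Partial reduction of the ester stops at the aluminium hemiacetal at −78 °C (stabilised by the α-oxygen), so the aldehyde is released only on work-up and both epoxide stereocentres are untouched.

Step 7
Reactants: 5 6-bromo-2,3-bis(benzyloxy)phenol; 9 (2S,3S)-3-[4-(benzyloxy)phenyl]oxirane-2-carbaldehyde
Product: 12 (2R,3R)-7,8-bis(benzyloxy)-2-[4-(benzyloxy)phenyl]chromane-3,4-diol (2,3-cis; C4 epimers), via dilithio phenoxide 10 (not isolated), via epoxy alcohol 11 (not isolated)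
Conditions: 5 (1.2 equiv), n-BuLi (2.4 equiv), THF, −78 °C; then 9, −78 °C; aq. NH4Cl; crude 11, PPTS (cat.), CH2Cl2, 0 °C
Reagents that add atoms: none
Why: Deprotonation and bromine–lithium exchange give an ortho-lithiated phenoxide that adds 1,2 to the aldehyde, and mild acid then lets the phenol oxygen open the benzylic epoxide carbon with inversion (6-endo opening of an aryl epoxide), so the cis-epoxide becomes the 2,3-cis flavan with C3 retained; the C4 epimer ratio does not matter.

Step 8
Reactants: 12 (2R,3R)-7,8-bis(benzyloxy)-2-[4-(benzyloxy)phenyl]chromane-3,4-diol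
Product: 13 (2R,3R)-3,4,7,8-tetrakis(benzyloxy)-2-[4-(benzyloxy)phenyl]chromane (2,3-cis; C4 epimers)
Conditions: NaH (2.5 equiv), BnBr (2.5 equiv), n-Bu4NI (cat.), DMF, 0 °C → rt
Reagents that add atoms: benzyl bromide, BrCc1ccccc1
Why: Williamson etherification of both secondary hydroxyls protects O3 for the rest of the route and turns O4 into an ionisable benzylic ether.

Step 9
Reactants: 13 (2R,3R)-3,4,7,8-tetrakis(benzyloxy)-2-[4-(benzyloxy)phenyl]chromane; 5 6-bromo-2,3-bis(benzyloxy)phenol
Product: 14 2,3-bis(benzyloxy)-6-bromo-4-{(2R,3R)-3,7,8-tris(benzyloxy)-2-[4-(benzyloxy)phenyl]chroman-4β-yl}phenol (2,3-cis-3,4-trans)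
Conditions: 5 (3 equiv), TMSOTf (0.5 equiv), CH2Cl2, −78 → −30 °C; aq. NaHCO3/MeOH work-up
Reagents that add atoms: none
Why: The Lewis acid ionises the C4 benzyl ether of either epimer to one benzylic cation (stabilised by O1 and the 7-benzyloxy group), which alkylates 5 in a Friedel–Crafts reaction para to its hydroxyl (the ortho carbon carries bromine) from the face anti to the 3-benzyloxy group, setting upper C4 as 4β as is usual for C4 arylation of 2,3-cis flavan-3-ol derivatives.

Step 10
Reactants: 14 the bromophenol from step 9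
Product: 16 2,3-bis(benzyloxy)-4-{(2R,3R,4S)-3,7,8-tris(benzyloxy)-2-[4-(benzyloxy)phenyl]chroman-4-yl}phenol, via dilithio derivative 15 (not isolated)
Conditions: n-BuLi (2.2 equiv), THF, −78 °C; then MeOH, aq. NH4Cl
Reagents that add atoms: none
Why: Phenol deprotonation and bromine–lithium exchange are fast at −78 °C and leave the benzyl ethers alone, and protonolysis replaces the blocking bromine by hydrogen, freeing the single ortho CH needed in step 11.

Step 11
Reactants: 16 the free phenol from step 10; 9 (2S,3S)-3-[4-(benzyloxy)phenyl]oxirane-2-carbaldehyde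
Product: 19 hepta-O-benzyl dimer with free lower 3,4-diol (upper unit as in 16; lower ring C 2α-aryl, 3α-OH, 4α-OH, that is 2R,3R,4R), via titanium phenoxide 17 (not isolated), via anti epoxy alcohol 18 (not isolated)
Conditions: Ti(OiPr)4 (1.1 equiv), toluene, rt, iPrOH removed in vacuo; fresh 9 (1.5 equiv), toluene/CH2Cl2, −20 °C → rt; aq. NaHCO3; crude 18, PPTS (cat.), CH2Cl2, 0 °C
Reagents that add atoms: none
Why: Proposed new method: the aryloxytitanium triisopropoxide 17 binds the aldehyde of 9 at the metal and delivers its ortho carbon (C4a of the lower unit) to the carbonyl through a six-membered cyclic transition state, rearomatisation giving the ortho-hydroxybenzylic epoxy alcohol 18 (new C4–C4a bond), and mild acid then lets the phenol oxygen open the epoxide at the benzylic carbon (new O1–C2 bond), closing lower ring C in a 6-endo-tet mode. The closest known reactions are the ortho-specific hydroxyalkylation of magnesium and titanium phenoxides with chiral α-alkoxy aldehydes and the acid-mediated 6-endo opening of aryl epoxides by a neighbouring phenol; the use of an epoxy aldehyde and the merging of both events into one annulation are untested. C4 is set by Felkin–Anh attack anti to the epoxide C–O bond, which gives the anti carbinol and hence the 3,4-cis diol; titanium is chosen because alkoxytitanium phenoxides are the non-chelating, anti-directing members of this reagent family, whereas halomagnesium phenoxides tend to chelate the α-oxygen (syn product) and carry a halide that could open the labile epoxide. C3 keeps the epoxide oxygen with retention and C2 is inverted in the ring closure, so the cis-epoxide becomes the 2,3-cis relationship. The step needs ortho C-attack rather than para or O-attack (secured by the single free ortho CH, the occupied para position and the metal template), anti rather than syn addition (secured by the two epoxide stereocentres under non-chelating titanium) and 6-endo rather than 5-exo closure (secured by the 4-benzyloxyphenyl group, which stabilises positive charge at C2).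

Step 12
Reactants: 19 hepta-O-benzyl dimer
Product: 20 epioritin-(4β→6)-epioritin-4α-ol (CNP0391561.1)
Conditions: H2 (1 atm), Pd(OH)2/C, THF/MeOH (1:1), rt; filtration and evaporation under argon
Reagents that add atoms: none
Why: Hydrogenolysis of the seven benzyl ethers in neutral solvent is much faster than cleavage of the ring benzylic C–O bonds (C2–O1, lower C4–OH) or of the doubly benzylic interflavan bond, and no stereocentre is touched.

**Compound list**

1 | 2,3-dihydroxybenzaldehyde | O=Cc1cccc(O)c1O | starting material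
2 | 2,3-bis(benzyloxy)benzaldehyde | O=Cc1cccc(OCc2ccccc2)c1OCc1ccccc1 | intermediate
3 | 2,3-bis(benzyloxy)phenyl formate | O=COc1cccc(OCc2ccccc2)c1OCc1ccccc1 | intermediate (not isolated)
4 | 2,3-bis(benzyloxy)phenol | Oc1cccc(OCc2ccccc2)c1OCc1ccccc1 | intermediate
5 | 6-bromo-2,3-bis(benzyloxy)phenol | Oc1c(Br)ccc(OCc2ccccc2)c1OCc1ccccc1 | intermediate
6 | 4-benzyloxybenzaldehyde | O=Cc1ccc(OCc2ccccc2)cc1 | starting material
7 | ethyl (Z)-3-[4-(benzyloxy)phenyl]prop-2-enoate | CCOC(=O)/C=C\c1ccc(OCc2ccccc2)cc1 | intermediate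
8 | ethyl (2S,3S)-3-[4-(benzyloxy)phenyl]oxirane-2-carboxylate (cis) | CCOC(=O)[C@H]1O[C@H]1c1ccc(OCc2ccccc2)cc1 | intermediate
9 | (2S,3S)-3-[4-(benzyloxy)phenyl]oxirane-2-carbaldehyde (cis) | O=C[C@H]1O[C@H]1c1ccc(OCc2ccccc2)cc1 | intermediate
10 | lithium 2,3-bis(benzyloxy)-6-lithiophenoxide | [Li]Oc1c([Li])ccc(OCc2ccccc2)c1OCc1ccccc1 | intermediate (not isolated)
11 | 2,3-bis(benzyloxy)-6-{hydroxy[cis-3-(4-benzyloxyphenyl)oxiran-2-yl]methyl}phenol, epoxide carbons as in 9, carbinol epimers | Oc1c(C(O)[C@H]2O[C@H]2c2ccc(OCc3ccccc3)cc2)ccc(OCc2ccccc2)c1OCc1ccccc1 | intermediate (not isolated)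
12 | (2R,3R)-7,8-bis(benzyloxy)-2-[4-(benzyloxy)phenyl]chromane-3,4-diol (2,3-cis; C4 epimers) | c1cc2c(c(OCc3ccccc3)c1OCc1ccccc1)O[C@H](c1ccc(OCc3ccccc3)cc1)[C@H](O)C2O | intermediate
13 | (2R,3R)-3,4,7,8-tetrakis(benzyloxy)-2-[4-(benzyloxy)phenyl]chromane (2,3-cis; C4 epimers) | c1cc2c(c(OCc3ccccc3)c1OCc1ccccc1)O[C@H](c1ccc(OCc3ccccc3)cc1)[C@H](OCc1ccccc1)C2OCc1ccccc1 | intermediate
14 | 2,3-bis(benzyloxy)-6-bromo-4-{(2R,3R)-3,7,8-tris(benzyloxy)-2-[4-(benzyloxy)phenyl]chroman-4β-yl}phenol (2,3-cis-3,4-trans) | C(c1ccccc1)Oc1ccc([C@H]2Oc3c(ccc(OCc4ccccc4)c3OCc3ccccc3)[C@H](c3cc(Br)c(O)c(OCc4ccccc4)c3OCc3ccccc3)[C@H]2OCc2ccccc2)cc1 | intermediate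
15 | dilithio derivative of 14 (lithium phenoxide, lithium in place of bromine) | C(c1ccccc1)Oc1ccc([C@H]2Oc3c(ccc(OCc4ccccc4)c3OCc3ccccc3)[C@H](c3cc([Li])c(O[Li])c(OCc4ccccc4)c3OCc3ccccc3)[C@H]2OCc2ccccc2)cc1 | intermediate (not isolated)
16 | 2,3-bis(benzyloxy)-4-{(2R,3R,4S)-3,7,8-tris(benzyloxy)-2-[4-(benzyloxy)phenyl]chroman-4-yl}phenol (2,3-cis-3,4-trans) | C(c1ccccc1)Oc1ccc([C@H]2Oc3c(ccc(OCc4ccccc4)c3OCc3ccccc3)[C@H](c3ccc(O)c(OCc4ccccc4)c3OCc3ccccc3)[C@H]2OCc2ccccc2)cc1 | intermediate
17 | triisopropoxytitanium phenoxide of 16 | C(c1ccccc1)Oc1ccc([C@H]2Oc3c(ccc(OCc4ccccc4)c3OCc3ccccc3)[C@H](c3ccc(O[Ti](OC(C)C)(OC(C)C)OC(C)C)c(OCc4ccccc4)c3OCc3ccccc3)[C@H]2OCc2ccccc2)cc1 | intermediate (not isolated)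
18 | anti ortho-adduct of 16 and 9: phenol carrying at its ortho carbon the carbinol CH(OH) bonded to the cis-epoxide (epoxide carbons as in 9) | C(c1ccccc1)Oc1ccc([C@H]2Oc3c(ccc(OCc4ccccc4)c3OCc3ccccc3)[C@H](c3cc([C@@H](O)[C@H]4O[C@H]4c4ccc(OCc5ccccc5)cc4)c(O)c(OCc4ccccc4)c3OCc3ccccc3)[C@H]2OCc2ccccc2)cc1 | intermediate (not isolated)
19 | hepta-O-benzyl dimer with free lower 3,4-diol (upper 2,3-cis-3,4-trans; lower all-cis, 2R,3R,4R) | C(c1ccccc1)Oc1ccc([C@H]2Oc3c(ccc(OCc4ccccc4)c3OCc3ccccc3)[C@H](c3cc4c(c(OCc5ccccc5)c3OCc3ccccc3)O[C@H](c3ccc(OCc5ccccc5)cc3)[C@H](O)[C@@H]4O)[C@H]2OCc2ccccc2)cc1 | intermediate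
20 | (2R,3R,4R)-6-[(2R,3R,4S)-3,7,8-trihydroxy-2-(4-hydroxyphenyl)chroman-4-yl]-2-(4-hydroxyphenyl)chromane-3,4,7,8-tetrol | Oc1ccc([C@H]2Oc3c(ccc(O)c3O)[C@H](c3cc4c(c(O)c3O)O[C@H](c3ccc(O)cc3)[C@H](O)[C@@H]4O)[C@H]2O)cc1 | target

**Step count and risks**

Total step count: 12. Longest linear sequence: 9 steps (steps 1, 2, 3, 7, 8, 9, 10, 11, 12 from 1; equally steps 4, 5, 6, 7, 8, 9, 10, 11, 12 from 6).

Step 11 is the most likely to fail and is the one unprecedented step. The titanium phenoxide may be too weak a carbon nucleophile, so that Lewis acid-induced opening or rearrangement of the labile epoxide outruns C–C bond formation, or the carbonyl addition may proceed with poor facial selectivity. The fallback sets out from 14, whose bromine sits on the very carbon that has to bond. Treatment with n-BuLi (2.2 equiv, THF, −78 °C) gives the dilithio derivative 15, which is not quenched but treated with 9 at −78 °C. Addition of the aryllithium under non-chelating conditions should give the anti epoxy alcohol 18 after protonation (any syn epimer to be separated), and PPTS in CH2Cl2 at 0 °C should close lower ring C, rejoining the route at 19. Both events are known reaction types (ortho-lithiophenoxide addition to an aldehyde, acid-mediated 6-endo phenol opening of an aryl epoxide); no compound outside the list arises (F0).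

Step 9 is the second risk. Ionisation of the 5-deoxy C4 benzyl ether may be slow, and the cation may be captured by a second molecule of 13 (self-condensation) or by the phenol oxygen instead of the bromine-deactivated ring carbon. The fallback sets out from 13. BnSH (3 equiv) with BF3·OEt2 in CH2Cl2 at −20 °C should trap the cation as the thioether (2R)-4β-(benzylsulfanyl)-3,7,8-tris(benzyloxy)-2-[4-(benzyloxy)phenyl]chromane F1 (2,3-cis-3,4-trans). F1 is then activated with the thiophilic salt AgBF4 in THF at 0 °C in the presence of 5 (3 equiv), which forms the C4–aryl bond without a strong acid and rejoins the route at 14.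

Step 5 is the third risk. Part of the cis geometry may be lost through a rotating radical intermediate, and enantioselection may be incomplete with the electron-rich cinnamate. The fallback sets out from 7. i-Bu2AlH (2.2 equiv, CH2Cl2, −78 °C) reduces the ester to (Z)-3-[4-(benzyloxy)phenyl]prop-2-en-1-ol F2. Sharpless epoxidation (Ti(OiPr)4, D-(−)-diisopropyl tartrate, t-BuOOH, 4 Å molecular sieves, CH2Cl2, −20 °C) should give the cis epoxy alcohol [(2R,3S)-3-(4-benzyloxyphenyl)oxiran-2-yl]methanol F3. F3 is oxidised at once under Parikh–Doering conditions (SO3·pyridine, DMSO, i-Pr2NEt, CH2Cl2, 0 °C) to 9, where the route is rejoined; this replaces steps 5 and 6.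

**Further compounds**

F0 | step 11 | none | none
F1 | step 9 | (2R)-4β-(benzylsulfanyl)-3,7,8-tris(benzyloxy)-2-[4-(benzyloxy)phenyl]chromane (2,3-cis-3,4-trans) | c1cc2c(c(OCc3ccccc3)c1OCc1ccccc1)O[C@H](c1ccc(OCc3ccccc3)cc1)[C@H](OCc1ccccc1)[C@H]2SCc1ccccc1
F2 | step 5 | (Z)-3-[4-(benzyloxy)phenyl]prop-2-en-1-ol | OC/C=C\c1ccc(OCc2ccccc2)cc1
F3 | step 5 | [(2R,3S)-3-(4-benzyloxyphenyl)oxiran-2-yl]methanol (cis) | OC[C@H]1O[C@H]1c1ccc(OCc2ccccc2)cc1
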